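**Retrosynthetic overview**
1. 27 ⇐ 26 ⇐ 25: acetonide hydrolysis, then hydrogenolysis of seven benzyl ethers and one diphenylmethylene ketal.
2. 25 ⇐ 24: cut the C4–C4a bonds of the top and middle pyran rings (not the C4–C6 interflavanyl bonds); both rings close at once by epoxide–arene cyclisation of a bis(epoxy aryl ether).
3. 24 ⇐ 15 + 16 + 19 + 16 + 2: two "arms", each built as aldehyde → trans-epoxy ketone → carbinol → aryl ether with inversion.
4. 15 ⇐ 3 + 7: chromone → (S)-flavanone → flav-3-ene → cis-dihydroxylation on the face of the aryl group → acetonide → formylation at flavan C-6.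
5. Ring order: bottom pyran ring (step 3), then top and middle pyran rings together (step 15).

Assumption and abbreviations: each chiral ligand or catalyst is the enantiomer that gives the configuration drawn; Bn = benzyl, Ar = 4-(benzyloxy)phenyl, Q = residue of 14 bonded through its C-8 (flavan C-6); top unit = unit without C-4 oxygen, bottom unit = the 3,4-diol unit.

**Step 1**
Reactants: 1 pyrogallol
Product: 2 2,2-diphenyl-1,3-benzodioxol-4-ol
Conditions: Ph2CCl2 (1.1 equiv), neat, 170 °C, 20 min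
Reagents that add atoms: dichlorodiphenylmethane, ClC(Cl)(c1ccccc1)c1ccccc1
Why: O,O-ketalisation of a catechol unit with a gem-dichloride; pyrogallol is symmetric, so only one 1,2-ketal can form and the third OH stays free.

**Step 2**
Reactants: 3 gallacetophenone
Product: 4 1-[3,4-bis(benzyloxy)-2-hydroxyphenyl]ethanone
Conditions: BnBr (2.1 equiv), K2CO3 (2.2 equiv), acetone, reflux
Reagents that add atoms: benzyl bromide, BrCc1ccccc1
Why: Williamson ether synthesis; the 2-OH is hydrogen-bonded to the acetyl group and is not alkylated with two equivalents of base.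

**Step 3**
Reactants: 4 1-[3,4-bis(benzyloxy)-2-hydroxyphenyl]ethanone
Product: 6 7,8-bis(benzyloxy)-4H-chromen-4-one, via enaminone 5 (not isolated)
Conditions: Me2NCH(OMe)2, toluene, 100 °C; then AcOH, 90 °C
Reagents that add atoms: N,N-dimethylformamide dimethyl acetal, COC(OC)N(C)C
Why: enaminone formation, then acid-promoted addition–elimination by the phenol (chromone synthesis via an enaminone).

**Step 4**
Reactants: 6 7,8-bis(benzyloxy)-4H-chromen-4-one; 7 [4-(benzyloxy)phenyl]boronic acid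
Product: 8 (2S)-7,8-bis(benzyloxy)-2-[4-(benzyloxy)phenyl]chroman-4-one
Conditions: 7 (2 equiv), [Rh(OH)(cod)]2 (1.5 mol %), MeO-F12-BIPHEP (3.3 mol %), toluene/H2O, 50 °C
Reagents that add atoms: none
Why: Hayashi–Miyaura rhodium-catalysed asymmetric 1,4-addition of an arylboronic acid to a chromone; the chiral bisphosphine controls the face of aryl transfer and sets C-2 as S (the series that becomes 2R in the flavan-3-ols).

**Step 5**
Reactants: 8 (2S)-7,8-bis(benzyloxy)-2-[4-(benzyloxy)phenyl]chroman-4-one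
Product: 10 (2S)-7,8-bis(benzyloxy)-2-[4-(benzyloxy)phenyl]-2H-chromene, via flavan-4-ol 9 (not isolated)
Conditions: NaBH4, THF/MeOH, 0 °C; then MsCl, Et3N, CH2Cl2, 0 °C to rt
Reagents that add atoms: none
Why: hydride reduction to the 2,4-cis alcohol, then mesylation of the benzylic alcohol and E1-type elimination under basic conditions give the flav-3-ene without touching C-2.

**Step 6**
Reactants: 10 (2S)-7,8-bis(benzyloxy)-2-[4-(benzyloxy)phenyl]-2H-chromene
Product: 13 (2R,3R,4R)-7,8-bis(benzyloxy)-2-[4-(benzyloxy)phenyl]chroman-3,4-diol, via iodo acetate 11 (not isolated), via hydroxy acetate 12 (not isolated)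
Conditions: I2 (1.0 equiv), AgOAc (2.2 equiv), AcOH/H2O, rt to 60 °C, dark; then K2CO3 (cat.), MeOH, rt
Reagents that add atoms: silver acetate, CC(=O)[O-].[Ag+]
Why: Woodward cis-dihydroxylation (wet Prévost reaction): iodonium forms anti to the 2-aryl group, acetate attacks benzylic C-4, silver-assisted displacement of iodide by the neighbouring acetate gives a cis-fused acetoxonium ion on the aryl face, and water then methanolysis give the 2,3-cis-3,4-cis diol (3R,4R).

**Step 7**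
Reactants: 13 (2R,3R,4R)-7,8-bis(benzyloxy)-2-[4-(benzyloxy)phenyl]chroman-3,4-diol
Product: 14 (3aS,4R,9bR)-6,7-bis(benzyloxy)-4-[4-(benzyloxy)phenyl]-2,2-dimethyl-3a,9b-dihydro-4H-[1,3]dioxolo[4,5-c]chromene
Conditions: Me2C(OMe)2, PPTS (cat.), acetone, rt
Reagents that add atoms: 2,2-dimethoxypropane, COC(C)(C)OC
Why: acetonide formation on the cis-1,2-diol by transketalisation; no stereocentre is touched.

**Step 8**
Reactants: 14 acetonide of 13
Product: 15 (3aS,4R,9bR)-6,7-bis(benzyloxy)-4-[4-(benzyloxy)phenyl]-2,2-dimethyl-3a,9b-dihydro-4H-[1,3]dioxolo[4,5-c]chromene-8-carbaldehyde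
Conditions: Cl2CHOMe, AgOTf, CH2Cl2, −78 °C; aq. NaHCO3
Reagents that add atoms: dichloromethyl methyl ether, ClC(Cl)OC; water, O
Why: Rieche formylation (electrophilic aromatic substitution) at the only position para to the ring oxygen and ortho to a benzyloxy group (flavan C-6); the low temperature spares the acetonide.

**Step 9**
Reactants: 15 aldehyde Q-CHO; 16 2-bromo-1-[4-(benzyloxy)phenyl]ethanone
Product: 17 [4-(benzyloxy)phenyl][(2S,3R)-3-Q-oxiran-2-yl]methanone
Conditions: 16 (1.3 equiv), LiOH·H2O, N-(9-anthracenylmethyl)cinchonidinium or -cinchoninium bromide (10 mol %, the pseudoenantiomer that gives 17), Bu2O, 4 °C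
Reagents that add atoms: none
Why: asymmetric Darzens condensation under chiral phase-transfer catalysis; aldol addition then intramolecular SN2 closure gives the trans epoxide, and the catalyst sets both epoxide carbons (2S,3R).

**Step 10**
Reactants: 17 [4-(benzyloxy)phenyl][(2S,3R)-3-Q-oxiran-2-yl]methanone
Product: 18 (S)-[4-(benzyloxy)phenyl][(2R,3R)-3-Q-oxiran-2-yl]methanol
Conditions: (S)-2-methyl-CBS-oxazaborolidine (0.3 equiv), catecholborane, toluene, −78 °C
Reagents that add atoms: none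
Why: Corey–Bakshi–Shibata reduction; reagent control (aryl as the large group) sets the carbinol as S, against the intrinsic anti preference of the epoxy ketone.

**Step 11**
Reactants: 18 (S)-[4-(benzyloxy)phenyl][(2R,3R)-3-Q-oxiran-2-yl]methanol; 19 2,3,4-trihydroxybenzaldehyde
Product: 21 2,3-bis(benzyloxy)-4-{(R)-[4-(benzyloxy)phenyl][(2S,3R)-3-Q-oxiran-2-yl]methoxy}benzaldehyde, via catechol ether 20 (not isolated)
Conditions: 19 (1.2 equiv), PPh3, DIAD, THF, 0 °C to rt; then DMF, K2CO3, BnBr, 40 °C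
Reagents that add atoms: benzyl bromide, BrCc1ccccc1
Why: Mitsunobu etherification through the most acidic 4-OH (para to CHO) with inversion at the carbinol carbon (S to R), then Williamson benzylation of the two remaining phenols in the same flask.

**Step 12**
Reactants: 21 aldehyde from step 11; 16 2-bromo-1-[4-(benzyloxy)phenyl]ethanone
Product: 22 [4-(benzyloxy)phenyl][(2R,3S)-3-aryloxiran-2-yl]methanone, aryl being the ring of 21
Conditions: 16 (1.3 equiv), LiOH·H2O, N-(9-anthracenylmethyl)cinchonidinium or -cinchoninium bromide (10 mol %, the pseudoenantiomer that gives 22), Bu2O, 4 °C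
Reagents that add atoms: none
Why: second asymmetric Darzens condensation; the pseudoenantiomeric phase-transfer catalyst gives the trans epoxide of opposite sense (2R,3S).

**Step 13**
Reactants: 22 epoxy ketone from step 12
Product: 23 (S)-carbinol of 22 with (2S,3S)-oxirane
Conditions: (S)-2-methyl-CBS-oxazaborolidine (0.3 equiv), catecholborane, toluene, −78 °C
Reagents that add atoms: none
Why: Corey–Bakshi–Shibata reduction, here matched with the anti preference of the epoxy ketone, sets the carbinol as S.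

**Step 14**
Reactants: 23 (S)-carbinol from step 13; 2 2,2-diphenyl-1,3-benzodioxol-4-ol
Product: 24 bis(epoxy aryl ether), the (R)-configured 2,2-diphenyl-1,3-benzodioxol-4-yl ether of 23
Conditions: 2 (1.5 equiv), PPh3, DIAD, toluene, 0 °C to rt
Reagents that add atoms: none
Why: Mitsunobu etherification with inversion (S to R) installs the aryl ether that becomes ring A and O-1 of the top unit.

**Step 15**
Reactants: 24 bis(epoxy aryl ether)
Product: 25 protected trimer (top 7,8-O-diphenylmethylene; seven O-benzyl groups; bottom 3,4-O-isopropylidene)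
Conditions: BF3·OEt2 (0.2 equiv), CH2Cl2, −78 to −40 °C; Et3N quench
Reagents that add atoms: none
Why: Proposed new method: a double intramolecular Friedel–Crafts epoxy–arene cyclisation in which BF3 opens each trans-epoxide at the benzylic carbon carrying the trioxygenated ring (cation stabilised by the para ether oxygen and the ortho benzyloxy group), and the tethered aryl ether attacks through its carbon ortho to the ether oxygen and para to the 7-oxygen in a six-membered transition state with inversion at C-4, so that both new rings are 3,4-trans (4β-aryl in the 2,3-cis top ring, 4α-aryl in the 2,3-trans middle ring) while C-2 and C-3 are carried over unchanged; the competing indane closure by the Ar ring is slow because its free positions are meta to oxygen; the closest known reaction type is the Lewis-acid-catalysed cyclisation of aryl ethers of trans-3-arylglycidols to trans-4-arylchroman-3-ols.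

**Step 16**
Reactants: 25 protected trimer
Product: 26 protected trimer with free bottom 3,4-diol
Conditions: AcOH/THF/H2O (3:1:1), 45 °C
Reagents that add atoms: none
Why: acid-catalysed acetal hydrolysis through the acetone-derived oxocarbenium ion, which does not break the C-4–O bond, so the cis-diol configuration is kept.

**Step 17**
Reactants: 26 protected trimer with free bottom 3,4-diol
Product: 27 epioritin-(4β→6)-oritin-(4α→6)-epioritin-4α-ol (target)
Conditions: H2 (1 atm), Pd(OH)2/C, THF/MeOH, rt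
Reagents that add atoms: none
Why: hydrogenolysis of seven aryl benzyl ethers and the diphenylmethylene ketal; under neutral conditions these cleave much faster than the benzylic C-4 alcohol and the ring C–O bonds.

**Compound list**
1 | pyrogallol (benzene-1,2,3-triol) | Oc1cccc(O)c1O | starting material
2 | 2,2-diphenyl-1,3-benzodioxol-4-ol | Oc1cccc2OC(c3ccccc3)(c3ccccc3)Oc12 | intermediate
3 | gallacetophenone, 1-(2,3,4-trihydroxyphenyl)ethanone | CC(=O)c1ccc(O)c(O)c1O | starting material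
4 | 1-[3,4-bis(benzyloxy)-2-hydroxyphenyl]ethanone | CC(=O)c1ccc(OCc2ccccc2)c(OCc2ccccc2)c1O | intermediate
5 | (E)-1-[3,4-bis(benzyloxy)-2-hydroxyphenyl]-3-(dimethylamino)prop-2-en-1-one | CN(C)/C=C/C(=O)c1ccc(OCc2ccccc2)c(OCc2ccccc2)c1O | intermediate
6 | 7,8-bis(benzyloxy)-4H-chromen-4-one | O=c1ccoc2c1ccc(OCc1ccccc1)c2OCc1ccccc1 | intermediate
7 | [4-(benzyloxy)phenyl]boronic acid | OB(O)c1ccc(OCc2ccccc2)cc1 | starting material
8 | (2S)-7,8-bis(benzyloxy)-2-[4-(benzyloxy)phenyl]chroman-4-one | O=C1C[C@@H](c2ccc(OCc3ccccc3)cc2)Oc2c1ccc(OCc1ccccc1)c2OCc1ccccc1 | intermediate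
9 | (2S,4S)-7,8-bis(benzyloxy)-2-[4-(benzyloxy)phenyl]chroman-4-ol (2,4-cis) | O[C@H]1C[C@@H](c2ccc(OCc3ccccc3)cc2)Oc2c1ccc(OCc1ccccc1)c2OCc1ccccc1 | intermediate
10 | (2S)-7,8-bis(benzyloxy)-2-[4-(benzyloxy)phenyl]-2H-chromene | C1=C[C@@H](c2ccc(OCc3ccccc3)cc2)Oc2c1ccc(OCc1ccccc1)c2OCc1ccccc1 | intermediate
11 | (2R,3R,4R)-7,8-bis(benzyloxy)-2-[4-(benzyloxy)phenyl]-3-iodochroman-4-yl acetate (2,3-trans-3,4-trans) | c1cc2c(c(OCc3ccccc3)c1OCc1ccccc1)O[C@H](c1ccc(OCc3ccccc3)cc1)[C@@H](I)[C@@H]2OC(C)=O | intermediate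
12 | (2R,3S,4R)-7,8-bis(benzyloxy)-2-[4-(benzyloxy)phenyl]-3-hydroxychroman-4-yl acetate (all-cis; the 3-O-acetyl isomer behaves the same) | c1cc2c(c(OCc3ccccc3)c1OCc1ccccc1)O[C@H](c1ccc(OCc3ccccc3)cc1)[C@H](O)[C@@H]2OC(C)=O | intermediate
13 | (2R,3R,4R)-7,8-bis(benzyloxy)-2-[4-(benzyloxy)phenyl]chroman-3,4-diol (2,3-cis-3,4-cis) | c1cc2c(c(OCc3ccccc3)c1OCc1ccccc1)O[C@H](c1ccc(OCc3ccccc3)cc1)[C@H](O)[C@@H]2O | intermediate
14 | (3aS,4R,9bR)-6,7-bis(benzyloxy)-4-[4-(benzyloxy)phenyl]-2,2-dimethyl-3a,9b-dihydro-4H-[1,3]dioxolo[4,5-c]chromene (acetonide of 13) | c1cc2c(c(OCc3ccccc3)c1OCc1ccccc1)O[C@H](c1ccc(OCc3ccccc3)cc1)[C@@H]1OC(C)(C)O[C@H]21 | intermediate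
15 | 8-carbaldehyde of 14 (formyl at flavan C-6), Q-CHO | O=Cc1cc2c(c(OCc3ccccc3)c1OCc1ccccc1)O[C@H](c1ccc(OCc3ccccc3)cc1)[C@@H]1OC(C)(C)O[C@H]21 | intermediate
16 | 2-bromo-1-[4-(benzyloxy)phenyl]ethanone | O=C(CBr)c1ccc(OCc2ccccc2)cc1 | starting material
17 | [4-(benzyloxy)phenyl][(2S,3R)-3-Q-oxiran-2-yl]methanone (trans) | O=C(c1ccc(OCc2ccccc2)cc1)[C@H]1O[C@@H]1c1cc2c(c(OCc3ccccc3)c1OCc1ccccc1)O[C@H](c1ccc(OCc3ccccc3)cc1)[C@@H]1OC(C)(C)O[C@H]21 | intermediate
18 | (S)-[4-(benzyloxy)phenyl][(2R,3R)-3-Q-oxiran-2-yl]methanol | O[C@@H](c1ccc(OCc2ccccc2)cc1)[C@H]1O[C@@H]1c1cc2c(c(OCc3ccccc3)c1OCc1ccccc1)O[C@H](c1ccc(OCc3ccccc3)cc1)[C@@H]1OC(C)(C)O[C@H]21 | intermediate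
19 | 2,3,4-trihydroxybenzaldehyde | O=Cc1ccc(O)c(O)c1O | starting material
20 | 4-{(R)-[4-(benzyloxy)phenyl][(2S,3R)-3-Q-oxiran-2-yl]methoxy}-2,3-dihydroxybenzaldehyde | O=Cc1ccc(O[C@H](c2ccc(OCc3ccccc3)cc2)[C@H]2O[C@@H]2c2cc3c(c(OCc4ccccc4)c2OCc2ccccc2)O[C@H](c2ccc(OCc4ccccc4)cc2)[C@@H]2OC(C)(C)O[C@H]32)c(O)c1O | intermediate
21 | 2,3-bis(benzyloxy)-4-{(R)-[4-(benzyloxy)phenyl][(2S,3R)-3-Q-oxiran-2-yl]methoxy}benzaldehyde | O=Cc1ccc(O[C@H](c2ccc(OCc3ccccc3)cc2)[C@H]2O[C@@H]2c2cc3c(c(OCc4ccccc4)c2OCc2ccccc2)O[C@H](c2ccc(OCc4ccccc4)cc2)[C@@H]2OC(C)(C)O[C@H]32)c(OCc2ccccc2)c1OCc1ccccc1 | intermediate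
22 | [4-(benzyloxy)phenyl][(2R,3S)-3-aryloxiran-2-yl]methanone, aryl = the benzaldehyde ring of 21 with its CHO carbon now oxirane C-3 | O=C(c1ccc(OCc2ccccc2)cc1)[C@@H]1O[C@H]1c1ccc(O[C@H](c2ccc(OCc3ccccc3)cc2)[C@H]2O[C@@H]2c2cc3c(c(OCc4ccccc4)c2OCc2ccccc2)O[C@H](c2ccc(OCc4ccccc4)cc2)[C@@H]2OC(C)(C)O[C@H]32)c(OCc2ccccc2)c1OCc1ccccc1 | intermediate
23 | (S)-carbinol obtained from 22, oxirane now (2S,3S) | O[C@@H](c1ccc(OCc2ccccc2)cc1)[C@@H]1O[C@H]1c1ccc(O[C@H](c2ccc(OCc3ccccc3)cc2)[C@H]2O[C@@H]2c2cc3c(c(OCc4ccccc4)c2OCc2ccccc2)O[C@H](c2ccc(OCc4ccccc4)cc2)[C@@H]2OC(C)(C)O[C@H]32)c(OCc2ccccc2)c1OCc1ccccc1 | intermediate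
24 | bis(epoxy aryl ether): 2,2-diphenyl-1,3-benzodioxol-4-yl ether of 23 with inverted (R) ether carbon; upper oxirane (2R,3S), lower oxirane (2S,3R) | c1ccc2OC(c3ccccc3)(c3ccccc3)Oc2c1O[C@H](c1ccc(OCc2ccccc2)cc1)[C@@H]1O[C@H]1c1ccc(O[C@H](c2ccc(OCc3ccccc3)cc2)[C@H]2O[C@@H]2c2cc3c(c(OCc4ccccc4)c2OCc2ccccc2)O[C@H](c2ccc(OCc4ccccc4)cc2)[C@@H]2OC(C)(C)O[C@H]32)c(OCc2ccccc2)c1OCc1ccccc1 | intermediate
25 | protected trimer: 27 with top 7,8-O-diphenylmethylene, middle and bottom 7,8-di-O-benzyl, three 4'-O-benzyl, bottom 3,4-O-isopropylidene; all nine stereocentres arranged as in 27 | c1ccccc1COc1ccc([C@H]2Oc3c(ccc4OC(c5ccccc5)(c5ccccc5)Oc34)[C@H](c3cc4c(c(OCc5ccccc5)c3OCc3ccccc3)O[C@H](c3ccc(OCc5ccccc5)cc3)[C@@H](O)[C@@H]4c3cc4c(c(OCc5ccccc5)c3OCc3ccccc3)O[C@H](c3ccc(OCc5ccccc5)cc3)[C@@H]3OC(C)(C)O[C@H]43)[C@H]2O)cc1 | intermediate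
26 | 25 without the isopropylidene group (free bottom 3,4-cis-diol) | c1ccccc1COc1ccc([C@H]2Oc3c(ccc4OC(c5ccccc5)(c5ccccc5)Oc34)[C@H](c3cc4c(c(OCc5ccccc5)c3OCc3ccccc3)O[C@H](c3ccc(OCc5ccccc5)cc3)[C@@H](O)[C@@H]4c3cc4c(c(OCc5ccccc5)c3OCc3ccccc3)O[C@H](c3ccc(OCc5ccccc5)cc3)[C@H](O)[C@@H]4O)[C@H]2O)cc1 | intermediate
27 | epioritin-(4β→6)-oritin-(4α→6)-epioritin-4α-ol; top (2R,3R,4S), middle (2R,3S,4R), bottom (2R,3R,4R) | Oc1ccc([C@H]2Oc3c(ccc(O)c3O)[C@H](c3cc4c(c(O)c3O)O[C@H](c3ccc(O)cc3)[C@@H](O)[C@@H]4c3cc4c(c(O)c3O)O[C@H](c3ccc(O)cc3)[C@H](O)[C@@H]4O)[C@H]2O)cc1 | target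

**Totals and risks**
Total step count: 17. Longest linear sequence: 16 steps (3 to 27, steps 2 to 17).

Most likely to fail, first: step 15. Two very electron-rich aryl epoxides must both close with inversion before Meinwald rearrangement or loss of C-4 control intervenes. The fallback sets out from 24: both epoxides are opened at the benzylic carbon with PhSH and Et3N in MeOH to give the bis(4-phenylsulfanyl) diol F1. The two benzylic cations are then released under non-acidic thiophilic activation (AgBF4, CH2Cl2, −40 °C), each closing its ring anti to the 3-hydroxyl. The fallback comes back to the route at 25.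

Second: step 11. The Mitsunobu reaction joins a hindered, ionisable benzylic carbinol that carries a labile epoxide to a phenol with a free catechol. The fallback sets out from 19: selective 4-O-allylation (allyl bromide, NaHCO3, DMF) gives 4-(allyloxy)-2,3-dihydroxybenzaldehyde F2. Benzylation (BnBr, K2CO3) gives 4-(allyloxy)-2,3-bis(benzyloxy)benzaldehyde F3. Deallylation with Pd(PPh3)4 and morpholine gives 2,3-bis(benzyloxy)-4-hydroxybenzaldehyde F4. Mitsunobu coupling of F4 with 18 then comes back to the route directly at 21.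

Third: step 9 (and likewise step 12). The asymmetric Darzens reaction uses a hindered, electron-rich aldehyde. The fallback sets out from 15: Claisen–Schmidt condensation with 1-[4-(benzyloxy)phenyl]ethanone (KOH, EtOH) gives the (E)-enone F5. Catalytic asymmetric nucleophilic epoxidation (La(OiPr)3, BINOL, Ph3As=O, t-BuOOH, or Juliá–Colonna conditions) then comes back to the route at 17, with the diastereomers separable because Q is enantiopure.

**Further compounds**
F1 | step 15 | bis(β-hydroxy phenyl sulfide) from 24: each oxirane opened at the aryl-bearing carbon by PhS with inversion | c1ccc2OC(c3ccccc3)(c3ccccc3)Oc2c1O[C@H](c1ccc(OCc2ccccc2)cc1)[C@H](O)[C@H](Sc1ccccc1)c1ccc(O[C@H](c2ccc(OCc3ccccc3)cc2)[C@@H](O)[C@@H](Sc2ccccc2)c2cc3c(c(OCc4ccccc4)c2OCc2ccccc2)O[C@H](c2ccc(OCc4ccccc4)cc2)[C@@H]2OC(C)(C)O[C@H]32)c(OCc2ccccc2)c1OCc1ccccc1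
F2 | step 11 | 4-(allyloxy)-2,3-dihydroxybenzaldehyde | O=Cc1ccc(OCC=C)c(O)c1O
F3 | step 11 | 4-(allyloxy)-2,3-bis(benzyloxy)benzaldehyde | O=Cc1ccc(OCC=C)c(OCc2ccccc2)c1OCc1ccccc1
F4 | step 11 | 2,3-bis(benzyloxy)-4-hydroxybenzaldehyde | O=Cc1ccc(O)c(OCc2ccccc2)c1OCc1ccccc1
F5 | step 9 | (E)-1-[4-(benzyloxy)phenyl]-3-Q-prop-2-en-1-one | O=C(/C=C/c1cc2c(c(OCc3ccccc3)c1OCc1ccccc1)O[C@H](c1ccc(OCc3ccccc3)cc1)[C@@H]1OC(C)(C)O[C@H]21)c1ccc(OCc2ccccc2)cc1
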